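**Plan**

- Retrosynthesis first removes the three O‑benzyl groups, then cuts the ring A aroyl C1–O4 ester bond to ring B, then cuts in one operation the ring B aroyl C1–O ester bond to O4 of ring C and the ring B C1–C6 bond.
- Enabling feature (each ring numbered C1 carbonyl‑bearing carbon, C2 hydroxyl, C4 para oxygen, C6 methyl): ring B is a 2,4‑dihydroxy‑6‑methylbenzoyl group sitting on O4 of ring C, which is a folded 3,5,7‑trioxooctanoyl chain carried by a phenol oxygen.
- Forward order: ring C is bought as orsellinic acid and benzylated at the carboxyl. Ring B is grown on O4 of ring C from an acylketene released by a diketo‑dioxinone and closed by aldol aromatisation. Ring A, bought as an aromatic ketone, is attached last.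
- Ring A acid: the O5 acetate comes from the acetyl group of the starting ketone by Baeyer–Villiger oxidation, and the carboxyl from a formyl group introduced next to the methyl.
- Stereochemistry: the target has no stereocentre. All control is chemo‑ and regiochemical: the hydrogen‑bonded C2 hydroxyls stay passive and the C4 hydroxyls react.

Key step: step 4

Assumption: 1‑(2,4‑dihydroxy‑6‑methylphenyl)ethan‑1‑one is taken as a catalogue compound; it is otherwise the Hoesch acetylation product of orcinol.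

**Route**

Step 1
Reactants: 1 2,2,6‑trimethyl‑4H‑1,3‑dioxin‑4‑one
Product: 2 2,2‑dimethyl‑6‑(2‑oxopropyl)‑4H‑1,3‑dioxin‑4‑one
Conditions: 1 (2 equiv), LiN(SiMe3)2 (2 equiv), THF, −78 °C; AcCl (1 equiv), −78 °C; aq. HCl
Reagents that add atoms: acetyl chloride, CC(=O)Cl
Why: The lithium dienolate formed at the C6 methyl is C‑acylated by acetyl chloride (Claisen‑type acylation of a vinylogous ester enolate), and the second equivalent of enolate takes up the acidic proton of the product so that it is not acylated again.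

Step 2
Reactants: 2 2,2‑dimethyl‑6‑(2‑oxopropyl)‑4H‑1,3‑dioxin‑4‑one
Product: 3 6‑(2,4‑dioxopentyl)‑2,2‑dimethyl‑4H‑1,3‑dioxin‑4‑one
Conditions: LiN(i‑Pr)2 (2.2 equiv), THF, −78 °C; MeC(O)N(OMe)Me, −78 → −20 °C; aq. HCl
Reagents that add atoms: N‑methoxy‑N‑methylacetamide, CON(C)C(C)=O
Why: Double deprotonation gives the 1,3‑dianion, whose terminal, less stabilised carbanion attacks the Weinreb amide (dianion Claisen condensation), and the chelated tetrahedral adduct prevents a second addition.

Step 3
Reactants: 4 orsellinic acid (2,4‑dihydroxy‑6‑methylbenzoic acid)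
Product: 5 benzyl orsellinate (benzyl 2,4‑dihydroxy‑6‑methylbenzoate)
Conditions: BnBr, KHCO3, DMF, rt
Reagents that add atoms: benzyl bromide, BrCc1ccccc1
Why: Hydrogencarbonate ionises only the carboxylic acid, so the carboxylate alone is benzylated (SN2 esterification) and both phenols stay free.

Step 4
Reactants: 3 6‑(2,4‑dioxopentyl)‑2,2‑dimethyl‑4H‑1,3‑dioxin‑4‑one; 5 benzyl orsellinate (1.5 equiv)
Product: 8 benzyl lecanorate (benzyl 4‑[(2,4‑dihydroxy‑6‑methylbenzoyl)oxy]‑2‑hydroxy‑6‑methylbenzoate), via acylketene 6 (not isolated), via aryl 3,5,7‑trioxooctanoate 7 (not isolated)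
Conditions: PhMe, 110 °C; then Et3N (cat.), CH2Cl2, rt; aq. HCl wash
Reagents that add atoms: none
Why: Heating 3 should expel acetone by a retro‑hetero‑Diels–Alder reaction to give acylketene 6, to which the free C4 phenol of 5 adds to form aryl triketo ester 7; triethylamine then enolises C2 of 7, which attacks the C7 ketone, and loss of water with enolisation of the C3 and C5 carbonyls aromatises ring B. The closest known reactions are the thermolysis of diketo‑dioxinones with alcohol capture and aldol aromatisation to resorcylate esters, and the formation of aryl acetoacetates from dioxinones and phenols. Ring B closes by a 6‑(enolexo)‑exo‑trig aldol condensation that forms its C1–C6 bond, and no stereocentre is created. The step needs chemoselectivity between the two phenols of 5, which the hydrogen bond from the C2 hydroxyl to the benzyl ester carbonyl secures, and the C2‑to‑C7 aldol is the only six‑membered carbocyclisation open to the chain. An amine base in an aprotic solvent spares the new aryl ester from solvolysis, and the excess of 5 should suppress capture of 6 by its own enol oxygen or by the phenol of 8.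

Step 5
Reactants: 9 1‑(2,4‑dihydroxy‑6‑methylphenyl)ethan‑1‑one
Product: 10 1‑[2,4‑bis(benzyloxy)‑6‑methylphenyl]ethan‑1‑one
Conditions: BnBr (2.3 equiv), K2CO3, DMF, 60 °C
Reagents that add atoms: benzyl bromide, BrCc1ccccc1
Why: Williamson ether synthesis, in which carbonate in warm DMF ionises both phenols, including the ketone‑chelated C2 hydroxyl, and each phenoxide displaces bromide.

Step 6
Reactants: 10 1‑[2,4‑bis(benzyloxy)‑6‑methylphenyl]ethan‑1‑one
Product: 11 2,4‑bis(benzyloxy)‑6‑methylphenyl acetate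
Conditions: mCPBA, TFA (cat.), CH2Cl2, 0 °C → rt
Reagents that add atoms: 3‑chloroperoxybenzoic acid, OOC(=O)c1cccc(Cl)c1
Why: Baeyer–Villiger oxidation, in which the electron‑rich, di‑ortho‑substituted aryl group migrates in preference to methyl, so the acetyl group becomes directly the acetate on the oxygen that will be O5 of ring A.

Step 7
Reactants: 11 2,4‑bis(benzyloxy)‑6‑methylphenyl acetate
Product: 13 4,6‑bis(benzyloxy)‑3‑formyl‑2‑methylphenyl acetate, via iminium salt 12 (not isolated)
Conditions: POCl3, DMF, 0 → 50 °C; then ice–water, rt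
Reagents that add atoms: N,N‑dimethylformamide, CN(C)C=O; water, O
Why: Vilsmeier–Haack formylation at the ring carbon that is para to one benzyloxy group, ortho to the other and next to the methyl, as is usual for 3,5‑dialkoxytoluenes, while the carbon between the two benzyloxy groups is shielded from the bulky chloroiminium ion.

Step 8
Reactants: 13 4,6‑bis(benzyloxy)‑3‑formyl‑2‑methylphenyl acetate
Product: 14 3‑acetoxy‑4,6‑bis(benzyloxy)‑2‑methylbenzoic acid (the ring A acid: C5 acetate, C2 and C4 benzyl ethers in ring A numbering)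
Conditions: NaClO2, NaH2PO4, 2‑methyl‑2‑butene, t‑BuOH/THF/H2O, rt
Reagents that add atoms: sodium chlorite, [Na+].[O-]Cl=O
Why: Pinnick oxidation of the aldehyde by chlorous acid under phosphate buffer, with the alkene scavenging hypochlorous acid, at a pH that leaves the aryl acetate and benzyl ethers untouched.

Step 9
Reactants: 14 3‑acetoxy‑4,6‑bis(benzyloxy)‑2‑methylbenzoic acid; 8 benzyl lecanorate
Product: 16 benzyl 4‑({4‑[(3‑acetoxy‑4,6‑bis(benzyloxy)‑2‑methylbenzoyl)oxy]‑2‑hydroxy‑6‑methylbenzoyl}oxy)‑2‑hydroxy‑6‑methylbenzoate, via mixed trifluoroacetic anhydride 15 (not isolated)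
Conditions: (CF3CO)2O, PhMe, rt
Reagents that add atoms: none
Why: Depside esterification through mixed anhydride 15, an acylium‑type donor able to react at the di‑ortho‑substituted carbonyl, and of the three phenols of 8 only the ring B C4 hydroxyl is not held in a hydrogen bond to an ester carbonyl, so the ester should form at ring B O4.

Step 10
Reactants: 16 the benzyl‑protected tridepside
Product: 17 4‑({4‑[(3‑acetoxy‑4,6‑dihydroxy‑2‑methylbenzoyl)oxy]‑2‑hydroxy‑6‑methylbenzoyl}oxy)‑2‑hydroxy‑6‑methylbenzoic acid (CNP0154030.0)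
Conditions: H2 (1 atm), Pd/C (10% palladium on carbon), EtOAc/THF, rt
Reagents that add atoms: none
Why: Catalytic hydrogenolysis cleaves the two benzyl ethers and the benzyl ester while aryl esters and the acetate are inert, and the neutral aprotic medium should keep the acetate on O5 from migrating to the freed O4.

**Compound list**

1 | 2,2,6‑trimethyl‑4H‑1,3‑dioxin‑4‑one | CC1=CC(=O)OC(C)(C)O1 | starting material
2 | 2,2‑dimethyl‑6‑(2‑oxopropyl)‑4H‑1,3‑dioxin‑4‑one | CC(=O)CC1=CC(=O)OC(C)(C)O1 | intermediate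
3 | 6‑(2,4‑dioxopentyl)‑2,2‑dimethyl‑4H‑1,3‑dioxin‑4‑one | CC(=O)CC(=O)CC1=CC(=O)OC(C)(C)O1 | intermediate
4 | orsellinic acid (2,4‑dihydroxy‑6‑methylbenzoic acid) | Cc1cc(O)cc(O)c1C(=O)O | starting material
5 | benzyl orsellinate | Cc1cc(O)cc(O)c1C(=O)OCc1ccccc1 | intermediate
6 | 3,5,7‑trioxooct‑1‑en‑1‑one (acylketene) | CC(=O)CC(=O)CC(=O)C=C=O | intermediate (not isolated)
7 | benzyl 2‑hydroxy‑6‑methyl‑4‑[(3,5,7‑trioxooctanoyl)oxy]benzoate | CC(=O)CC(=O)CC(=O)CC(=O)Oc1cc(C)c(C(=O)OCc2ccccc2)c(O)c1 | intermediate (not isolated)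
8 | benzyl lecanorate (benzyl 4‑[(2,4‑dihydroxy‑6‑methylbenzoyl)oxy]‑2‑hydroxy‑6‑methylbenzoate) | Cc1cc(O)cc(O)c1C(=O)Oc1cc(C)c(C(=O)OCc2ccccc2)c(O)c1 | intermediate
9 | 1‑(2,4‑dihydroxy‑6‑methylphenyl)ethan‑1‑one | CC(=O)c1c(C)cc(O)cc1O | starting material
10 | 1‑[2,4‑bis(benzyloxy)‑6‑methylphenyl]ethan‑1‑one | CC(=O)c1c(C)cc(OCc2ccccc2)cc1OCc1ccccc1 | intermediate
11 | 2,4‑bis(benzyloxy)‑6‑methylphenyl acetate | CC(=O)Oc1c(C)cc(OCc2ccccc2)cc1OCc1ccccc1 | intermediate
12 | N‑{[3‑acetoxy‑4,6‑bis(benzyloxy)‑2‑methylphenyl]methylidene}‑N‑methylmethanaminium dichlorophosphate | CC(=O)Oc1c(C)c(C=[N+](C)C)c(OCc2ccccc2)cc1OCc1ccccc1.[O-]P(=O)(Cl)Cl | intermediate (not isolated)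
13 | 4,6‑bis(benzyloxy)‑3‑formyl‑2‑methylphenyl acetate | CC(=O)Oc1c(C)c(C=O)c(OCc2ccccc2)cc1OCc1ccccc1 | intermediate
14 | 3‑acetoxy‑4,6‑bis(benzyloxy)‑2‑methylbenzoic acid | CC(=O)Oc1c(C)c(C(=O)O)c(OCc2ccccc2)cc1OCc1ccccc1 | intermediate
15 | 3‑acetoxy‑4,6‑bis(benzyloxy)‑2‑methylbenzoic trifluoroacetic anhydride | CC(=O)Oc1c(C)c(C(=O)OC(=O)C(F)(F)F)c(OCc2ccccc2)cc1OCc1ccccc1 | intermediate (not isolated)
16 | benzyl 4‑({4‑[(3‑acetoxy‑4,6‑bis(benzyloxy)‑2‑methylbenzoyl)oxy]‑2‑hydroxy‑6‑methylbenzoyl}oxy)‑2‑hydroxy‑6‑methylbenzoate | CC(=O)Oc1c(C)c(C(=O)Oc2cc(C)c(C(=O)Oc3cc(C)c(C(=O)OCc4ccccc4)c(O)c3)c(O)c2)c(OCc2ccccc2)cc1OCc1ccccc1 | intermediate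
17 | 4‑({4‑[(3‑acetoxy‑4,6‑dihydroxy‑2‑methylbenzoyl)oxy]‑2‑hydroxy‑6‑methylbenzoyl}oxy)‑2‑hydroxy‑6‑methylbenzoic acid (CNP0154030.0) | CC(=O)Oc1c(O)cc(O)c(C(=O)Oc2cc(C)c(C(=O)Oc3cc(C)c(C(=O)O)c(O)c3)c(O)c2)c1C | target

**Count and risks**

Total step count: 10. Longest linear sequence: 6 steps (9 → 10 → 11 → 13 → 14 → 16 → 17; steps 5 to 10).

Steps most likely to fail:

1. Step 4. The aryl triketo ester carries a good aryloxide leaving group. It may lactonise through its C5 enol oxygen, or fall back to the ketene, faster than the carbocyclic aldol closes. The ketene may also be intercepted by its own enol oxygen or by the free phenol of the product, giving a pyranone or oligomers. The fallback sets out from 4 and 5 and comes back at 8, making the hindered ester by acylation. Orsellinic acid 4 is acetylated on both phenols (Ac2O, pyridine, 0 °C → rt, aqueous work‑up) to 2,4‑diacetoxy‑6‑methylbenzoic acid F1. F1 is esterified with the C4 phenol of 5 by trifluoroacetic anhydride in toluene to benzyl 4‑[(2,4‑diacetoxy‑6‑methylbenzoyl)oxy]‑2‑hydroxy‑6‑methylbenzoate F2. The two phenyl acetates are then removed with cold dilute ammonia in aqueous THF at 0 °C, which should spare the di‑ortho‑substituted depside ester and the benzyl ester, to give 8.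

2. Step 9. The hindered acyl donor may react slowly, so that site selectivity among the three phenols of 8 is lost, the electron‑rich ring B is acylated on carbon, or trifluoroacetylation wins. The fallback sets out from 14 and 5 and comes back at 16, making the A–B ester before the B–C ester and doing without 8. Acid 14 is condensed (trifluoroacetic anhydride, toluene) with the C4 hydroxyl of commercial 2,4‑dihydroxy‑6‑methylbenzaldehyde, which offers only one other, chelated hydroxyl, to give 4‑formyl‑3‑hydroxy‑5‑methylphenyl 3‑acetoxy‑4,6‑bis(benzyloxy)‑2‑methylbenzoate F3. Chlorite oxidation (NaClO2, NaH2PO4, 2‑methyl‑2‑butene) converts the aldehyde into 4‑{[3‑acetoxy‑4,6‑bis(benzyloxy)‑2‑methylbenzoyl]oxy}‑2‑hydroxy‑6‑methylbenzoic acid F4. F4 is then esterified with the C4 phenol of 5 (trifluoroacetic anhydride, toluene) to give 16.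

3. Step 7. Substitution at the crowded carbon between methyl and benzyloxy may be slow, with erosion of the aryl acetate during the acidic hydrolysis of the iminium salt. The fallback sets out from 11 and comes back at 13, replacing direct formylation by halogenation and carbonylation. N‑Bromosuccinimide in MeCN at 0 °C should brominate the same carbon to give 4,6‑bis(benzyloxy)‑3‑bromo‑2‑methylphenyl acetate F5. Palladium‑catalysed reductive carbonylation (Pd(OAc)2, di(1‑adamantyl)‑n‑butylphosphine, CO/H2, TMEDA, toluene, 100 °C) then gives aldehyde 13 under non‑acidic, non‑hydrolytic conditions.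

**Further compounds**

F1 | step 4 | 2,4‑diacetoxy‑6‑methylbenzoic acid | CC(=O)Oc1cc(C)c(C(=O)O)c(OC(C)=O)c1
F2 | step 4 | benzyl 4‑[(2,4‑diacetoxy‑6‑methylbenzoyl)oxy]‑2‑hydroxy‑6‑methylbenzoate | CC(=O)Oc1cc(C)c(C(=O)Oc2cc(C)c(C(=O)OCc3ccccc3)c(O)c2)c(OC(C)=O)c1
F3 | step 9 | 4‑formyl‑3‑hydroxy‑5‑methylphenyl 3‑acetoxy‑4,6‑bis(benzyloxy)‑2‑methylbenzoate | CC(=O)Oc1c(C)c(C(=O)Oc2cc(C)c(C=O)c(O)c2)c(OCc2ccccc2)cc1OCc1ccccc1
F4 | step 9 | 4‑{[3‑acetoxy‑4,6‑bis(benzyloxy)‑2‑methylbenzoyl]oxy}‑2‑hydroxy‑6‑methylbenzoic acid | CC(=O)Oc1c(C)c(C(=O)Oc2cc(C)c(C(=O)O)c(O)c2)c(OCc2ccccc2)cc1OCc1ccccc1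
F5 | step 7 | 4,6‑bis(benzyloxy)‑3‑bromo‑2‑methylphenyl acetate | CC(=O)Oc1c(C)c(Br)c(OCc2ccccc2)cc1OCc1ccccc1
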